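**Retrosynthetic overview**

1. The CH2 bridge is cut last (phenolic Mannich base → ortho-quinone methide + enol C–H), giving chromene 15 and the (4R)-triketone 10 (ring A of the target: C1 carbonyl, C2 bridge carbon, C3 and C5 enol carbons, C4 quaternary, C6 acyl-bearing).
2. 10 comes from the aromatic benzoate 7 by ligand-controlled dearomative prenylation at C4, followed by loss of the C2 ester, which until then blocks the only other alkylatable ring carbon.
3. Ring A is built in one operation from two open-chain C3 units: diene 3 supplies C2–C3–C4 and methyl malonyl chloride supplies C5–C6–C1; the bonds formed are C4–C5 (acylation) and C1–C2 (Claisen closure). What allows this is that ring A is a cyclohexane-1,3,5-trione enol: the oxygen-bearing C1, C3 and C5 alternate with the carbon-substituted C2, C4 and C6, a cyclized tri-β-keto chain at the phloroglucinol oxidation level that is an aromatic benzoate as long as C4 carries only methyl.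
4. Ring order: benzene ring A (step 3, dearomatized in step 5); the pyran ring of the chromene (step 9) on purchased phloroglucinol; the two halves are joined in step 11.

Key step: step 3

Remark: ring-A compounds are drawn in the enol tautomer of the target SMILES and CIP descriptors refer to these drawings (S in 8 and 9, R in 10 and 17, same spatial arrangement); methyl 3-methylbut-2-en-1-yl carbonate is taken as purchasable (otherwise one routine step from prenol and methyl chloroformate).

**Route**

Step 1
Reactants: 1 methyl 3-oxopentanoate
Product: 2 methyl 3-(trimethylsilyloxy)pent-2-enoate (E/Z mixture)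
Conditions: Me3SiCl, Et3N, hexane, rt
Reagents that add atoms: chlorotrimethylsilane, C[Si](C)(C)Cl
Why: O-silylation of the enolizable β-keto ester under amine base gives the 3-silyloxy enoate, the standard first stage of a 1,3-bis(silyl enol ether) (Chan-type diene) preparation.

Step 2
Reactants: 2 methyl 3-(trimethylsilyloxy)pent-2-enoate
Product: 3 1-methoxy-1,3-bis(trimethylsilyloxy)penta-1,3-diene (mixture of geometric isomers)
Conditions: LiN(iPr)2, THF, −78 °C; then Me3SiCl, −78 °C to rt
Reagents that add atoms: chlorotrimethylsilane, C[Si](C)(C)Cl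
Why: Kinetic deprotonation of the vinylogous ester and O-silylation of the dienolate gives the 1,3-bis(silyl enol ether), a neutral equivalent of the β-keto ester 1,3-dianion.

Step 3
Reactants: 3 1-methoxy-1,3-bis(trimethylsilyloxy)penta-1,3-diene; 4 methyl 3-chloro-3-oxopropanoate (methyl malonyl chloride)
Product: 6 methyl 2,4,6-trihydroxy-3-methylbenzoate, via dimethyl 4-methyl-3,5-dioxoheptanedioate 5 (not isolated)
Conditions: CH2Cl2, −78 °C to rt; then evaporate, NaOMe, MeOH, 65 °C; aq. HCl
Reagents that add atoms: none
Why: The terminal carbon of diene 3 (future C4) attacks the acid chloride of 4 (future C5) and, after loss of Me3SiCl and methanolysis of the second silyl group, gives the open-chain tri-β-keto diester 5; methoxide then forms its polyanion, in which the carbanion at C2 (between ketone C3 and its ester) adds to the ester carbonyl C1 at the other chain end, expels methoxide, and the resulting cyclohexane-1,3,5-trione enolizes to the aromatic benzoate 6. The closest known reactions are the uncatalysed terminal acylation of 1,3-bis(silyl enol ethers) by acid chlorides and the classical Claisen-type cyclization of 3-oxoglutarate/malonate-derived and other poly-β-keto esters to phloroglucinols. The single ring closure is a 6-(enolendo)-exo-trig Claisen (Dieckmann-type) acylation, and no stereocentre is created. The step needs terminal rather than central acylation of 3, which the vinylogous silyl ketene acetal terminus should secure in the absence of a Lewis acid, and closure through carbon rather than oxygen, which should be secured because the alternative 4-hydroxy-2-pyranone is reopened by methoxide while the aromatic phenoxide of 6 is an irreversible sink. The 1,3,5-trioxygenation of ring A is what lets all six ring carbons arrive at the correct oxidation level from a β-keto ester and a malonyl unit, with the methyl group and the ester handle already in place.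

Step 4
Reactants: 6 methyl 2,4,6-trihydroxy-3-methylbenzoate
Product: 7 methyl 2,4,6-trihydroxy-3-methyl-5-(2-methylpropanoyl)benzoate
Conditions: 2-methylpropanoyl chloride, AlCl3, PhNO2–CH2Cl2, rt to 50 °C
Reagents that add atoms: 2-methylpropanoyl chloride, CC(C)C(Cl)=O
Why: Friedel–Crafts acylation of the phloroglucinol ring can occur only at its single free position (C6 of ring A), and the methyl ester tolerates AlCl3.

Step 5
Reactants: 7 methyl 2,4,6-trihydroxy-3-methyl-5-(2-methylpropanoyl)benzoate
Product: 8 methyl (3S)-2,4-dihydroxy-3-methyl-3-(3-methylbut-2-en-1-yl)-5-(2-methylpropanoyl)-6-oxocyclohexa-1,4-diene-1-carboxylate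
Conditions: methyl 3-methylbut-2-en-1-yl carbonate, Pd2(dba)3·CHCl3 (2.5 mol %), DACH-phenyl Trost ligand (7.5 mol %; whichever antipode furnishes the (3S) product), THF, 0 °C to rt
Reagents that add atoms: methyl 3-methylbut-2-en-1-yl carbonate, COC(=O)OCC=C(C)C
Why: Proposed new method: zerovalent palladium ionizes the carbonate to a cationic (π-prenyl)palladium complex of the chiral diphosphine, and the methoxide released with CO2 deprotonates 7 at its most acidic hydroxyl (on C3, para to the ketone); the phloroglucinolate should attack the unsubstituted allyl terminus outer-sphere through C4, the only ring carbon not deactivated by an acyl or ester group, and the ligand amide N–H/phenolate contact is expected to select one face because the charge sits on the ester-flanked side of C4; the closest known reactions are the palladium-catalysed asymmetric allylic dearomatization of naphthols, the palladium-catalysed asymmetric linear prenylation of 3-substituted oxindoles to quaternary centres and the racemic palladium-catalysed dearomative allylation of acylphloroglucinols; the stereocentre at C4 is thus set under ligand control (Tsuji–Trost type).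

Step 6
Reactants: 8 methyl (3S)-2,4-dihydroxy-3-methyl-3-(3-methylbut-2-en-1-yl)-5-(2-methylpropanoyl)-6-oxocyclohexa-1,4-diene-1-carboxylate
Product: 10 (4R)-3,5-dihydroxy-4-methyl-4-(3-methylbut-2-en-1-yl)-2-(2-methylpropanoyl)cyclohexa-2,5-dien-1-one, via ring-A carboxylic acid 9 (not isolated)
Conditions: LiI, EtOAc, reflux; then 1 M HCl, rt
Reagents that add atoms: none
Why: SN2 demethylation of the ester by iodide (Krapcho-type dealkoxycarbonylation) gives the 2-carboxy-1,3-dione 9, which should lose CO2 spontaneously on acidification; the quaternary C4 is not involved, so its configuration is retained.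

Step 7
Reactants: 11 phloroglucinol
Product: 12 2-methyl-1-(2,4,6-trihydroxyphenyl)propan-1-one
Conditions: 2-methylpropanoyl chloride, AlCl3, PhNO2–CH2Cl2, rt
Reagents that add atoms: 2-methylpropanoyl chloride, CC(C)C(Cl)=O
Why: Friedel–Crafts monoacylation of phloroglucinol is a standard entry to acylphloroglucinols; the first acyl group deactivates the ring against a second.

Step 8
Reactants: 12 2-methyl-1-(2,4,6-trihydroxyphenyl)propan-1-one
Product: 13 1-[2,6-dihydroxy-4-(2-methylbut-3-yn-2-yloxy)phenyl]-2-methylpropan-1-one
Conditions: 3-chloro-3-methylbut-1-yne, DBU, CuCl2·2H2O (1 mol %), MeCN, 0 °C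
Reagents that add atoms: 3-chloro-3-methylbut-1-yne, CC(C)(Cl)C#C
Why: Copper-catalysed propargylic etherification should take place at the 4-hydroxyl, which is the most acidic and the only one not chelated to the ketone.

Step 9
Reactants: 13 1-[2,6-dihydroxy-4-(2-methylbut-3-yn-2-yloxy)phenyl]-2-methylpropan-1-one
Product: 14 1-(5,7-dihydroxy-2,2-dimethyl-2H-chromen-6-yl)-2-methylpropan-1-one
Conditions: xylene, 140 °C
Reagents that add atoms: none
Why: Thermal aryl propargyl ether Claisen rearrangement, 1,5-hydrogen shift and oxa-6π electrocyclization close the pyran ring; because the ether oxygen is para to the acyl group and both ortho carbons are equivalent, only the 6-acyl-5,7-dihydroxy chromene can form.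

Step 10
Reactants: 14 1-(5,7-dihydroxy-2,2-dimethyl-2H-chromen-6-yl)-2-methylpropan-1-one
Product: 15 1-{8-[(dimethylamino)methyl]-5,7-dihydroxy-2,2-dimethyl-2H-chromen-6-yl}-2-methylpropan-1-one
Conditions: N,N-dimethylmethyleneiminium iodide, CH2Cl2, rt; aq. NaHCO3
Reagents that add atoms: N,N-dimethylmethyleneiminium iodide, C=[N+](C)C.[I-]
Why: Mannich aminomethylation can occur only at C8, the single free position of the electron-rich ring.

Step 11
Reactants: 10 (4R)-3,5-dihydroxy-4-methyl-4-(3-methylbut-2-en-1-yl)-2-(2-methylpropanoyl)cyclohexa-2,5-dien-1-one; 15 1-{8-[(dimethylamino)methyl]-5,7-dihydroxy-2,2-dimethyl-2H-chromen-6-yl}-2-methylpropan-1-one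
Product: 17 (4R)-2-{[5,7-dihydroxy-2,2-dimethyl-6-(2-methylpropanoyl)-2H-chromen-8-yl]methyl}-3,5-dihydroxy-4-methyl-4-(3-methylbut-2-en-1-yl)-6-(2-methylpropanoyl)cyclohexa-2,5-dien-1-one (target), via ortho-quinone methide 16 (not isolated)
Conditions: toluene, 90 °C, Ar
Reagents that add atoms: none
Why: Thermal elimination of dimethylamine from the phenolic Mannich base gives ortho-quinone methide 16, which should be captured at its methylene carbon by the acidic enol carbon C2 of 10 (Michael addition with rearomatization), the established Mannich-base route to methylene-bridged acylphloroglucinol dimers; C4 is untouched.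

**Compound list**

1 | methyl 3-oxopentanoate | CCC(=O)CC(=O)OC | starting material
2 | methyl 3-(trimethylsilyloxy)pent-2-enoate (E/Z mixture) | CCC(O[Si](C)(C)C)=CC(=O)OC | intermediate
3 | 1-methoxy-1,3-bis(trimethylsilyloxy)penta-1,3-diene (mixture of geometric isomers) | CC=C(O[Si](C)(C)C)C=C(OC)O[Si](C)(C)C | intermediate
4 | methyl 3-chloro-3-oxopropanoate (methyl malonyl chloride) | COC(=O)CC(Cl)=O | starting material
5 | dimethyl 4-methyl-3,5-dioxoheptanedioate | COC(=O)CC(=O)C(C)C(=O)CC(=O)OC | intermediate
6 | methyl 2,4,6-trihydroxy-3-methylbenzoate | COC(=O)c1c(O)cc(O)c(C)c1O | intermediate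
7 | methyl 2,4,6-trihydroxy-3-methyl-5-(2-methylpropanoyl)benzoate | COC(=O)c1c(O)c(C)c(O)c(C(=O)C(C)C)c1O | intermediate
8 | methyl (3S)-2,4-dihydroxy-3-methyl-3-(3-methylbut-2-en-1-yl)-5-(2-methylpropanoyl)-6-oxocyclohexa-1,4-diene-1-carboxylate | CC(C)=CC[C@]1(C)C(O)=C(C(=O)OC)C(=O)C(C(=O)C(C)C)=C1O | intermediate
9 | (3S)-2,4-dihydroxy-3-methyl-3-(3-methylbut-2-en-1-yl)-5-(2-methylpropanoyl)-6-oxocyclohexa-1,4-diene-1-carboxylic acid | CC(C)=CC[C@]1(C)C(O)=C(C(=O)O)C(=O)C(C(=O)C(C)C)=C1O | intermediate
10 | (4R)-3,5-dihydroxy-4-methyl-4-(3-methylbut-2-en-1-yl)-2-(2-methylpropanoyl)cyclohexa-2,5-dien-1-one | CC(C)=CC[C@]1(C)C(O)=CC(=O)C(C(=O)C(C)C)=C1O | intermediate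
11 | phloroglucinol (benzene-1,3,5-triol) | Oc1cc(O)cc(O)c1 | starting material
12 | 2-methyl-1-(2,4,6-trihydroxyphenyl)propan-1-one | CC(C)C(=O)c1c(O)cc(O)cc1O | intermediate
13 | 1-[2,6-dihydroxy-4-(2-methylbut-3-yn-2-yloxy)phenyl]-2-methylpropan-1-one | CC(C)C(=O)c1c(O)cc(OC(C)(C)C#C)cc1O | intermediate
14 | 1-(5,7-dihydroxy-2,2-dimethyl-2H-chromen-6-yl)-2-methylpropan-1-one | CC(C)C(=O)c1c(O)cc2OC(C)(C)C=Cc2c1O | intermediate
15 | 1-{8-[(dimethylamino)methyl]-5,7-dihydroxy-2,2-dimethyl-2H-chromen-6-yl}-2-methylpropan-1-one | CC(C)C(=O)c1c(O)c(CN(C)C)c2OC(C)(C)C=Cc2c1O | intermediate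
16 | 5-hydroxy-2,2-dimethyl-8-methylidene-6-(2-methylpropanoyl)-2H-chromen-7(8H)-one (ortho-quinone methide) | C=C1C(=O)C(C(=O)C(C)C)=C(O)C2=C1OC(C)(C)C=C2 | intermediate
17 | (4R)-2-{[5,7-dihydroxy-2,2-dimethyl-6-(2-methylpropanoyl)-2H-chromen-8-yl]methyl}-3,5-dihydroxy-4-methyl-4-(3-methylbut-2-en-1-yl)-6-(2-methylpropanoyl)cyclohexa-2,5-dien-1-one | CC(C)=CC[C@]1(C)C(O)=C(Cc2c(O)c(C(=O)C(C)C)c(O)c3c2OC(C)(C)C=C3)C(=O)C(C(=O)C(C)C)=C1O | target

**Step count and risks**

Total steps: 11. Longest linear sequence: 7 (steps 1–6 and 11); steps 7–10 form the chromene branch.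

Steps most likely to fail:

1. Step 5 (proposed new method). Facial discrimination at C4 may be poor, allylation may occur at oxygen, or the nucleophile may attack the substituted allyl terminus (reverse prenylation). The fallback sets out from 7 and uses known chemistry: alkylative dearomatization with prenyl bromide in aqueous KOH at 0 °C should give the racemic methyl 2,4-dihydroxy-3-methyl-3-(3-methylbut-2-en-1-yl)-5-(2-methylpropanoyl)-6-oxocyclohexa-1,4-diene-1-carboxylate F1. Demethylation and decarboxylation as in step 6 then give racemic 3,5-dihydroxy-4-methyl-4-(3-methylbut-2-en-1-yl)-2-(2-methylpropanoyl)cyclohexa-2,5-dien-1-one F2. Its enantiomers are separated by preparative chromatography on a chiral stationary phase, and the (4R)-enantiomer is 10, where the route is rejoined.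

2. Step 3. Ring closure may go through oxygen (lactonization) instead of carbon, methoxide may cleave the diketone (retro-Claisen), or the diene may be acylated at its central carbon. The fallback sets out from 5, isolated after aqueous work-up of the acylation, and changes the one-pot anionic closure into a two-stage ring transformation: DBU in toluene at 80 °C closes 5 at oxygen to 4-hydroxy-6-(2-methoxy-2-oxoethyl)-5-methyl-2H-pyran-2-one F3, which is purified. Mg(OMe)2 in MeOH at reflux then reopens the lactone and templates the Claisen closure through carbon (pyranone-to-phloroglucinol rearrangement), returning to the route at 6.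

3. Step 11. The methylene bridge may exchange between the partners (retro-Michael/Michael scrambling to symmetrical dimers), the quinone methide may self-condense, or the liberated amine may condense with the triketone. The fallback sets out from 10 and reverses the polarity of the coupling: Mannich reaction of 10 with N,N-dimethylmethyleneiminium iodide gives (4R)-2-[(dimethylamino)methyl]-3,5-dihydroxy-4-methyl-4-(3-methylbut-2-en-1-yl)-6-(2-methylpropanoyl)cyclohexa-2,5-dien-1-one F4. With chromene 14 in MeCN at 40 °C, F4 should lose dimethylamine to the 2-methylene triketone, which is trapped by C8 of 14 in a Friedel–Crafts-type conjugate addition, arriving at 17.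

Further compounds

F1 | step 5 | racemic methyl 2,4-dihydroxy-3-methyl-3-(3-methylbut-2-en-1-yl)-5-(2-methylpropanoyl)-6-oxocyclohexa-1,4-diene-1-carboxylate | CC(C)=CCC1(C)C(O)=C(C(=O)OC)C(=O)C(C(=O)C(C)C)=C1O
F2 | step 5 | racemic 3,5-dihydroxy-4-methyl-4-(3-methylbut-2-en-1-yl)-2-(2-methylpropanoyl)cyclohexa-2,5-dien-1-one | CC(C)=CCC1(C)C(O)=CC(=O)C(C(=O)C(C)C)=C1O
F3 | step 3 | 4-hydroxy-6-(2-methoxy-2-oxoethyl)-5-methyl-2H-pyran-2-one | COC(=O)CC1=C(C)C(O)=CC(=O)O1
F4 | step 11 | (4R)-2-[(dimethylamino)methyl]-3,5-dihydroxy-4-methyl-4-(3-methylbut-2-en-1-yl)-6-(2-methylpropanoyl)cyclohexa-2,5-dien-1-one | CC(C)=CC[C@]1(C)C(O)=C(CN(C)C)C(=O)C(C(=O)C(C)C)=C1O
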